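1. Late in Wednesday's run, at 25.0 min, E read 60%, as at 15.0 min (60%), with D down to 1%. So I took E to stop when D stops, and its end value to be the share of spent D that took the E path.

| flask | D | X | temperature | remark | time |
|---|---|---|---|---|---|
| Thursday's | 0.10 M | 0.070 M | 35 °C | run made earlier |  |
| Wednesday's | 0.050 M | 0.070 M | 46 °C | run made earlier |  |
| Tuesday's | 0.20 M | 0.070 M | 35 °C | run made earlier |  |
| Saturday's | 0.10 M | 0.11 M | 46 °C | run made earlier |  |
| winter | 0.10 M (fed, over 12 min) | 0.0700 M | 40 °C | all else is in the flask from the start; the feed brings no volume worth counting | 20 min |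
| dusk | 0.10 M (fed, over 12 min) | 0.0700 M |  | the addition at 20 °C, then warmed to 40 °C; the feed brings no volume worth counting | 20 min |
| autumn | 0.10 M | 0.0700 M | 40 °C | everything together at the start | 20 min |
| summer | 0.10 M | 0.0700 M (in portions, 4, over 12 min) | 40 °C | first portion at the start, last at 12 min | 20 min |

| run | time / min | E / % | J / % | D / % |
|---|---|---|---|---|
| Thursday's | 4.00 | 19 | 20 | 61 |
| Thursday's | 8.00 | 29 | 29 | 41 |
| Thursday's | 12.0 | 37 | 34 | 30 |
| Thursday's | 15.0 | 39 | 33 | 25 |
| Thursday's | 20.0 | 48 | 37 | 19 |
| Wednesday's | 5.00 | 47 | 32 | 19 |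
| Wednesday's | 10.0 | 58 | 32 | 3 |
| Wednesday's | 15.0 | 60 | 26 | 0 |
| Wednesday's | 20.0 | 59 | 24 | 0 |
| Wednesday's | 25.0 | 60 | 21 | 1 |
| Tuesday's | 5.00 | 20 | 20 | 60 |
| Tuesday's | 10.0 | 32 | 25 | 40 |
| Tuesday's | 15.0 | 45 | 23 | 30 |
| Tuesday's | 20.0 | 53 | 25 | 21 |
| Tuesday's | 25.0 | 55 | 24 | 17 |
| Saturday's | 2.00 | 29 | 30 | 40 |
| Saturday's | 6.00 | 45 | 38 | 12 |
| Saturday's | 12.0 | 51 | 33 | 0 |
| Saturday's | 15.0 | 53 | 28 | 0 |
| Saturday's | 25.0 | 50 | 23 | 0 |

(standard deviation of a reading: 1.5 percentage points)

- what is said of J includes L
- steps that have been proposed: D + X -> J; D -> E; 2 X -> G; X + J <-> L; J <-> Q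

1. the flask that comes out highest in amount of E, in percent of the D charged; "all alike" if 1.5 percentage points covers them all (winter / dusk / autumn / summer / all alike)
2. amount of E at the end, in percent of the D charged, winter
3. amount of E at the end, in percent of the D charged, dusk
4. amount of E at the end, in percent of the D charged, autumn
5. amount of E at the end, in percent of the D charged, summer

2. One pair looked wrong. Tuesday's run had twice the D of Thursday's at the same X and temperature, and D → E, taken as first order in D, uses no X, so I looked for the same percentage of E. Yet at 20.0 min Tuesday's run read more E than Thursday's, 53% against 48%.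

3. Both D steps are first order in D, so [D] cancels from their ratio, and at a given [X] D falls pseudo-first-order. The rate of E over the rate of J is then a constant divided by [X]. By that time the J read in Tuesday's run stood for about 0.0500 M of X taken, more than the 0.0370 M in Thursday's. So Tuesday's [X] ran lower, and E gained.

4. I read that constant from first readings, as E/J times [X] averaged as the start minus half the J formed: 0.0570 M in Thursday's run at 35 °C, 0.0918 M in Saturday's at 46 °C. Taking ln b as straight in temperature between them gives 0.0708 M, my balance concentration b at 40 °C, the [X] at which D splits evenly between E and J. The share of the D being spent at a given moment that goes to E is b/(b + [X]).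

5. Autumn starts at 0.0700 M of X, giving 50.3% to E. Summer's first portion gives 0.0175 M, below b, and 80.2%. I expected summer on top.

6. The forecast also chose summer: 70% (63% to 76%) for summer, "X kept low throughout, little J"; autumn 60% (56% to 65%), winter 59% (53% to 65%), dusk 45% (38% to 52%).

7. Summer gave 69.2%, above autumn 56.5%, winter 53.0% and dusk 41.5%; winter fell below the forecast's 59%. Just before its last addition, summer held X at 36.1% of its charge, with E already 61.0%. That is 0.0253 M; taking it as a rough stand-in for summer's [X] over the whole run, b gives a share of 73.7%, and with 4.7% of D left, an estimate of 70.2% as E, against the 69.2% found.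

    D + X → J (k = 0.0320 /M/s, Ea = 56.0 kJ/mol)
    D → E (k = 0.00170 /s, Ea = 99.0 kJ/mol)
    2 X → G (k = 0.00400 /M/s, Ea = 51.0 kJ/mol)
    X + J ⇌ L, settled at all times (K = 11.0 /M, ΔH = −65.0 kJ/mol)
    J ⇌ Q (K = 5.40, k = 3.80 × 10⁻⁴ /s, Ea = 107 kJ/mol, ΔH = −73.0 kJ/mol)
    (constants at 40 °C)

8. Dusk stopped at 12 min was still at 20 °C. Carrying b down by the same trend gives 0.0297 M. With mean [X] 0.0586 M and 83.4% of D left, that makes 5.58% as E. The flask gave 4.01%.

The earlier runs and the new flask are simulated from invented constants, noise included.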